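All runs come from a simulation for substances that don't exist; the scatter is artificial.

A small charge of capture agent, 0.400 mM, sits in this flask beside far larger charges of substrate and both partners. I want to know what stops it. Target reaches 32.7% at 10.0 min, and the last step from 8.00 min adds 0.3 percentage points, with a scatter of 0.5 points on each reading.

- red: substrate 20 mM; fresh partner 30 mM; coupling partner 30 mM; capture agent 0.40 mM; the very flask that is asked about, followed so far
- flask: substrate 20 mM; fresh partner 30.0 mM; coupling partner 30.0 mM; capture agent 0.400 mM; time 15 min

- red (time / min: target / %): 2.00: 11.8; 4.00: 23.7; 5.00: 26.2; 8.00: 32.4; 10.0: 32.7

(scatter of a reading: 0.5 percentage points)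

- dawn: at 15 min add substrate, 50.0% of the amount charged, then wait 5.0 min
- dusk: at 15 min take out 90% of the target then present, then wait 5.0 min
- autumn: at 15 min add coupling partner, 50.0% of the amount charged, then wait 5.0 min
- noon: change nothing and wait 5.0 min more

- what is taken out of target is counted as made
- additions bring no volume worth counting

- target, in percent of the substrate first charged, at 15 min
- the option that brings most further target ("none" if no option brings more than 2 percentage points) (dawn / dusk / autumn / noon / none)
- target present, with what was taken out counted in, in percent of the substrate first charged, after dawn
- target present, with what was taken out counted in, in percent of the substrate first charged, after autumn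

The readings can't name what stops the flask. My bet is the coupling partner as limiting reagent, which I take to be used by both other reagents. So I carry its return, the target made per amount of coupling partner charged:

return = 6.54 mM / 30 mM = 0.218

The autumn dose then brings:

gain = 0.218 × 15.0 mM / 20 mM = 16 points

I therefore commit to about 32.7% now, to autumn as best, and to 49.1% after autumn.

Now set beside this flask the neighbour charged with 120 mM of coupling partner. Its budget at the same return is 26.2 mM, more than the 20 mM of substrate. So I expect the neighbour to stop on substrate, and this flask on coupling partner.

The forecast gives 32.9% now, none as best, 33% after dawn and 33% after autumn. Its ground is this: “The plateau is therefore kinetic death, not a limit set by reagents.” It parts from me on the best option.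

The flask gives 35.3% now and autumn as best, with 7.3 points further. Dawn ends at 35.7% and autumn at 42.6%, above the forecast and below my figure.

    substrate + coupling partner → open intermediate (k = 0.176 /M/s)
    coupling partner + fresh partner → second intermediate (k = 0.219 /M/s)
    open intermediate + second intermediate → target (k = 1.19 /M/s)
    2 open intermediate → homo product (k = 0.390 /M/s)
    second intermediate + capture agent → trapped intermediate (k = 1.63 /M/s)
    second intermediate → side product (k = 0.00444 /s)

In this flask coupling partner stands at 1.1% of its charge at 15.0 min, and on the autumn dose my return of 0.218 promises 16 points where the flask brings 7.3 points. On the neighbour, the budget above the substrate charge points to substrate, and substrate stands at 0% at 15.0 min, fresh partner likewise at 0%, with 58% of the coupling partner left. The spent part of that coupling partner, at my return, gives 54.9% of target. The neighbour holds 74.2% of target beside 22.6% of homo product.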